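# Proposed total synthesis of betaethrin E (22)

## Structural features

Betaethrin E (22) consists of two benzene rings joined by one ether oxygen, between C6 of ring B and C2' of ring A. Ring B is a methyl salicylate: C1 carries CO2Me, C2 a hydrogen-bonded OH, C4 a methyl group and C6 the ether oxygen, so the ester carbon is flanked by two oxygen-bearing carbons. Ring A is a 1,2,4-trioxygenated benzyl alcohol: C1' carries the CH2O-palmitoyl arm, C2' the ether oxygen, C3' a free OH and C5' a methoxy group para to the ether oxygen. There is no stereocentre and no stereogenic double bond, so no stereocentres stand next to each other and nothing has to be set or guarded against epimerisation. The fragile groups are the benzylic palmitate (an ester at a carbon that can ionise with help from the ortho aryloxy group), the oxidation-prone ring A, and the two phenols that must stay unacylated. The real difficulty is the tri-ortho-substituted diaryl ether between two electron-rich rings, a poor case for aryl C–O coupling, together with the need to acylate one of three hydroxyl groups. The key step exploits the C6–C1–C2 array of ring B (O-aryl, ester and OH on adjacent carbons). This array is the polarity pattern of a 4-oxygenated 2-pyranone-3-carboxylate (pyranone C3–C6 become ring B C1–C4) joined to an O–C≡C–H unit (ring B C6 and C5), so the ether oxygen enters on an alkyne and is never attached to an aromatic carbon.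

## Logic of the disconnections

**22 ⇒ 20 + 21.** The bond cut is the benzylic C–O bond of the ester, which in the forward sense forms between the benzylic carbon of 20 and a carboxylate oxygen of 21. The long acyl chain would survive neither an alkyllithium nor acidic methanol, so it is attached last. This removes sixteen carbons and reduces the problem to the triol 20. The forward step must pick one primary alcohol out of three hydroxyl groups without protection. Activating the alcohol rather than the acid achieves this, because a phenol oxygen on an sp2 carbon cannot be displaced.

**20 ⇒ 19.** The O–H bonds of the ring B phenol, the ring A phenol and the benzylic alcohol are replaced by one acetate and two methoxymethyl ethers. All three groups are acid-labile toward methanol, so a single operation releases 20. The forward step must not ionise the benzylic C–O bond.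

**19 ⇒ 11 + 17.** The bonds cut are C1–C6 and C4–C5 of ring B, with a CO2 bridge restored across C1 and C4. This is the key disconnection. It delivers ring B and the hindered diaryl ether together from two fragments of similar size, and it replaces an aryl C–O coupling by a cycloaddition of an alkynyl ether. The forward step needs complete regiocontrol and a 2π partner that tolerates heating. It also needs a diene that stays electron-poor although it carries the C2 oxygen.

**11 ⇒ 8 ⇒ 7 ⇒ 6 ⇒ 5.** In this order the cuts are the alkyne π bonds (back to a 1,2-dichlorovinyl ether with two C–Cl bonds), the acetal C–O bond of the benzylic ether, the benzylic C–H bond (back to the aldehyde) and the vinyl C–O bond. The dichlorovinyl group is a robust carrier of the alkyne and also protects the central phenol from the moment it is installed. The flanking oxygens can therefore be protected at different times with no temporary group on the central oxygen. The forward steps require the hindered, aldehyde-conjugated phenoxide of 5 to add to a chloroalkyne made in the flask, and the acetals to survive an alkyllithium at low temperature.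

**5 ⇒ 4 ⇒ 2 ⇒ 1.** The cuts are the aryl–CHO bond ortho to the phenol, then the phenol C–O bond (traced back to an aryl aldehyde by oxygen insertion), then the acetal. Each substituent is placed by construction. Oxygen insertion puts the free OH where the formyl group of 1 stood, para to OMe and ortho to the protected oxygen. The only open ortho position of 4 then takes the new carbon. This gives a commercial starting material and no regiochemical ambiguity. The demands are a high migratory aptitude of the electron-rich ring and survival of the acetal toward the peracid and the magnesium salt.

**17 ⇒ 16 ⇒ 12 + 13.** The cuts are the O–acyl bond of the enol acetate, then the lactone C–O bond and the C–C bond between the malonate carbon and the ketone-bearing acyl carbon. The pyranone is a malonate joined to an acetoacetyl unit, so two bulk chemicals suffice. The forward step needs C-acylation rather than O-acylation of the malonate and fast capture of the acylketene before it dimerises.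

## Other disconnections considered

**Alternative 1:** Ring A is cut at C1–C2, C2–C3, C4–C5 and C5–C6 (ring A numbered from the CH2O-bearing carbon C1 to the ether carbon C6). Ring B with its ether oxygen is kept intact on an acyclic chain. In the forward key step, irradiation of the diazoketone methyl 2-{[(1E)-2-({[tert-butyl(dimethyl)silyl]oxy}methyl)-4-diazo-3-oxobut-1-en-1-yl]oxy}-6-(methoxymethoxy)-4-methylbenzoate A1 triggers a Wolff rearrangement to a (2-aryloxyvinyl)ketene. This adds (2+2) to methoxyacetylene A2. The cyclobutenone opens in a four-electron electrocyclic step, closes in a six-electron step and tautomerises to the diaryl ether A3, which has a free C5 phenol, a silyl ether on the benzylic oxygen and a MOM ether on ring B.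

- In its favour: ring A is built with full regiocontrol from acyclic carbons, and its three oxygens emerge already differentiated. On this point it is better than the chosen plan, because the phenol that is free in 22 is born free and the benzylic oxygen can be released on its own.
- In its favour: the ether C–O bond is made by addition–elimination at a vinylic carbon, which is as easy as the O-vinylation used for 6.
- Against it here: A1 is a diazomethyl ketone of a β-aryloxy enone. Its preparation needs an acid chloride and diazomethane, and the β-aryloxy enone is an addition–elimination site that can lose the ring B oxygen to any nucleophile on the way.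
- Against it here: A2 is volatile and unstable and must be made fresh, and the photochemical step runs dilute.
- Comparison: on mechanism the two plans are equal, since both are pericyclic cascades whose regiochemistry is fixed by polarity. On structure Alternative 1 is better for hydroxyl differentiation. On step economy the one-step ring A is paid for by a multi-step assembly of A1 and a three-step end game (desilylation, acylation, MOM removal), so no clear saving is expected. The chosen plan avoids diazo and photochemical operations.

**Alternative 2:** Ring A is cut at C6–C1, and its carbons are traced to a 4-pyranone derived from chelidonic acid A4, which serves as a masked 1,3,5-triketone. The ether bond is made beforehand by alkylating a ring B phenol at a primary carbon. In the forward key step, aqueous Ba(OH)2 opens the pyranone methyl 2-hydroxy-4-methyl-6-({4-oxo-6-[(trityloxy)methyl]-4H-pyran-2-yl}methoxy)benzoate A5 to the triketone methyl 2-hydroxy-4-methyl-6-{[2,4,6-trioxo-7-(trityloxy)heptyl]oxy}benzoate A6. The aryloxy-bearing methylene of A6 adds to the distal carbonyl, and dehydration gives the resorcinol methyl 2-{2,4-dihydroxy-6-[(trityloxy)methyl]phenoxy}-6-hydroxy-4-methylbenzoate A7.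

- In its favour: the ether C–O bond is formed by an SN2 reaction at sp3 carbon, which is better than any aryl C–O coupling and equal in spirit to the chosen plan. The materials are cheap, and no organometallic reagent or sensitive alkyne is needed.
- Against it here: both terminal methylenes of A6 can act as the aldol donor, so the direction of folding is not fixed by the substrate.
- Against it here: hot aqueous hydroxide threatens the methyl salicylate ester.
- Against it here: A7 carries three phenols, of which only the one para to the ether oxygen must be methylated.
- Against it here: the two hydroxymethyl arms derived from A4 must be desymmetrised statistically.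
- Comparison: on structure the chosen plan is stronger, since every substituent of rings A and B is placed by construction. On mechanism the chosen cycloaddition is regiochemically determined and the aldol folding is not. On step economy Alternative 2 is at best equal, because reduction, desymmetrisation, alkylation, selective methylation and detritylation surround its key step.

**Alternative 3:** Ring B is cut at C1–C2 and C5–C6. The forward key step is a normal-demand (4+2) cycloaddition between the push–pull alkyne methyl 3-{4-methoxy-2-(methoxymethoxy)-6-[(methoxymethoxy)methyl]phenoxy}prop-2-ynoate A8 and the vinylketene silyl acetal [(1-methoxy-3-methylbuta-1,3-dien-1-yl)oxy]trimethylsilane A9. Loss of methanol and desilylation give methyl 2-hydroxy-6-{4-methoxy-2-(methoxymethoxy)-6-[(methoxymethoxy)methyl]phenoxy}-4-methylbenzoate A10.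

- In its favour: A8 comes from the same acetylide as 11 by carboxylation and is far more stable than a terminal ynol ether. On this point it is better than the chosen plan.
- In its favour: A9 is one step from a commercial ester, against two steps for 17, and A10 has the ring B phenol already free. This is a small advantage in step count.
- In its favour: the regiochemistry is set by polarity, as in the chosen plan.
- Against it here: the aryloxy group donates into the alkyne carbon that must accept the diene terminus, and this carbon sits next to a 2,6-disubstituted ring. The dienophile is therefore deactivated electronically and sterically, and forcing conditions would destroy the labile A9.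
- Against it here: a stepwise conjugate addition can expel aryloxide from the β-carbon, which would lose ring A.
- Against it here: aromatisation has a branch point, loss of methanol or loss of silanol, and the second leads to a methyl ether that is a dead end.
- Comparison: in the chosen plan both partners are activated in the matched sense, and aromatisation can only expel CO2. Alternative 3 is the closest competitor and serves below as the fallback for the key step.

Key step: step 10

Remark: 22 is achiral. The only stereochemical elements in the route are the E double bond of the dichlorovinyl ethers 6–8 and the two bridgeheads of the transient adduct 18, which forms as a racemate and is aromatised at once.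

Remark: the atom mapping of the key step was checked against 22 and is self-consistent, so the connectivity of 11, 17 and 19 is used unchanged. Ring B C1–C4 come from pyranone C3–C6, ring B C5 and C6 from the alkyne, and the OMe of ring A is para to the ether oxygen.

Remark: ring A is entered from 2-hydroxy-4-methoxybenzaldehyde (1), not from its 5-methoxy isomer. The central phenol is carried as its 1,2-dichlorovinyl ether from step 4 onward, so no temporary protecting group for that phenol is needed.

## Route

Step 1
Reactants: 1 2-hydroxy-4-methoxybenzaldehyde
Product: 2 4-methoxy-2-(methoxymethoxy)benzaldehyde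
Conditions: MOMCl, i-Pr2NEt, CH2Cl2, 0 °C to rt
Reagents that add atoms: chloromethyl methyl ether, COCCl
Why: O-alkylation of the phenol by the reactive α-chloro ether (Williamson-type acetal formation); the amine base overcomes the hydrogen bond to the aldehyde and the aldehyde itself is inert.

Step 2
Reactants: 2 4-methoxy-2-(methoxymethoxy)benzaldehyde
Product: 4 4-methoxy-2-(methoxymethoxy)phenol, via aryl formate 3 (not isolated)
Conditions: mCPBA, CH2Cl2, 0 °C to rt; aq. NaHCO3 wash; then K2CO3 (cat.), MeOH, rt
Reagents that add atoms: meta-chloroperoxybenzoic acid, OOC(=O)c1cccc(Cl)c1
Why: Baeyer–Villiger (Dakin-type) oxidation; the aryl group bearing a para methoxy and an ortho acetal oxygen migrates in preference to hydrogen, and mild methanolysis of formate 3 frees the phenol exactly where the formyl group stood.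

Step 3
Reactants: 4 4-methoxy-2-(methoxymethoxy)phenol
Product: 5 2-hydroxy-5-methoxy-3-(methoxymethoxy)benzaldehyde
Conditions: MgCl2, Et3N, (CH2O)n, MeCN, 80 °C
Reagents that add atoms: formaldehyde (from paraformaldehyde), C=O
Why: magnesium-mediated ortho-formylation of a phenol (Casnati–Skattebøl reaction); the magnesium phenoxide delivers formaldehyde to the only free ortho carbon and a second formaldehyde oxidises the benzylic alkoxide by hydride transfer. The non-acidic medium should leave the MOM ether intact.

Step 4
Reactants: 5 2-hydroxy-5-methoxy-3-(methoxymethoxy)benzaldehyde
Product: 6 2-{[(E)-1,2-dichloroethenyl]oxy}-5-methoxy-3-(methoxymethoxy)benzaldehyde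
Conditions: Cl2C=CHCl, K2CO3, DMF, 70 °C
Reagents that add atoms: trichloroethylene, ClC=C(Cl)Cl
Why: base-induced elimination turns trichloroethylene into dichloroacetylene in solution (never isolated), and the phenoxide adds to it; anti addition followed by protonation gives the E-1,2-dichlorovinyl ether. This is the established O-vinylation of phenols, and the aldehyde has no acidic α-hydrogen.

Step 5
Reactants: 6 2-{[(E)-1,2-dichloroethenyl]oxy}-5-methoxy-3-(methoxymethoxy)benzaldehyde
Product: 7 (2-{[(E)-1,2-dichloroethenyl]oxy}-5-methoxy-3-(methoxymethoxy)phenyl)methanol
Conditions: NaBH4, MeOH/THF, 0 °C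
Reagents that add atoms: none
Why: hydride reduction of the aryl aldehyde; vinyl chlorides and acetals do not react with borohydride.

Step 6
Reactants: 7 (2-{[(E)-1,2-dichloroethenyl]oxy}-5-methoxy-3-(methoxymethoxy)phenyl)methanol
Product: 8 2-{[(E)-1,2-dichloroethenyl]oxy}-5-methoxy-1-(methoxymethoxy)-3-[(methoxymethoxy)methyl]benzene
Conditions: MOMCl, i-Pr2NEt, CH2Cl2, 0 °C to rt
Reagents that add atoms: chloromethyl methyl ether, COCCl
Why: acetal protection of the primary benzylic alcohol; it is the only hydroxyl group present because the central phenol is already masked as the dichlorovinyl ether.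

Step 7
Reactants: 8 2-{[(E)-1,2-dichloroethenyl]oxy}-5-methoxy-1-(methoxymethoxy)-3-[(methoxymethoxy)methyl]benzene
Product: 11 2-(ethynyloxy)-5-methoxy-1-(methoxymethoxy)-3-[(methoxymethoxy)methyl]benzene, via chloroethynyl ether 9 (not isolated), via lithium acetylide 10 (not isolated)
Conditions: n-BuLi (2.5 equiv), THF, −78 to −40 °C; then sat. aq. NH4Cl, −78 °C; cold work-up, used at once
Reagents that add atoms: none
Why: the first equivalent of butyllithium removes the vinyl proton and LiCl is eliminated to give 9; the second exchanges chlorine for lithium to give 10, which is protonated. This is the standard conversion of dichlorovinyl ethers into ynol ethers. At −78 °C directed lithiation next to the MOM groups should not compete.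

Step 8
Reactants: 12 dimethyl malonate; 13 2,2,6-trimethyl-4H-1,3-dioxin-4-one
Product: 16 methyl 4-hydroxy-6-methyl-2-oxo-2H-pyran-3-carboxylate, via acetylketene 14 (not isolated), via acetoacetylmalonate 15 (not isolated)
Conditions: NaH, THF, 0 °C; then 13 added slowly, PhMe, 110 °C; 1 M HCl work-up
Reagents that add atoms: none
Why: thermal retro-(4+2) cleavage of 13 releases acetone and acetylketene 14, which C-acylates the sodium malonate; in 15 the enol oxygen of the methyl ketone closes onto one ester carbonyl (lactonisation with loss of methanol) to give the stable pyranone enolate. Slow addition keeps 14 dilute and suppresses its dimerisation.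

Step 9
Reactants: 16 methyl 4-hydroxy-6-methyl-2-oxo-2H-pyran-3-carboxylate
Product: 17 methyl 4-(acetyloxy)-6-methyl-2-oxo-2H-pyran-3-carboxylate
Conditions: AcCl, Et3N, CH2Cl2, 0 °C; non-aqueous work-up (filtration, evaporation)
Reagents that add atoms: acetyl chloride, CC(=O)Cl
Why: O-acylation of the acidic 4-hydroxyl; C3 is blocked, so C-acylation cannot compete. The enol acetate is itself an acyl donor, so it is kept dry and used fresh.

Step 10
Reactants: 11 2-(ethynyloxy)-5-methoxy-1-(methoxymethoxy)-3-[(methoxymethoxy)methyl]benzene; 17 methyl 4-(acetyloxy)-6-methyl-2-oxo-2H-pyran-3-carboxylate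
Product: 19 methyl 2-(acetyloxy)-6-{4-methoxy-2-(methoxymethoxy)-6-[(methoxymethoxy)methyl]phenoxy}-4-methylbenzoate, via bridged lactone adduct 18 (not isolated)
Conditions: 17 (2 equiv), PhMe, 110–130 °C, sealed tube, 4 Å MS
Reagents that add atoms: none
Why: The electron-poor 2-pyranone 17 is the 4π component and the ynol ether 11 the electron-rich 2π component of an inverse-electron-demand Diels–Alder reaction. The closest known reaction type is the cycloaddition of 2-pyranone-3-carboxylates with ketene acetals, ynamines or alkoxyalkynes followed by decarboxylation. Bond formation should be asynchronous: the terminal alkyne carbon, β to oxygen and carrying the largest HOMO coefficient, attacks pyranone C6, the vinylogous acceptor terminus of both carbonyl groups, and the oxygen-bearing carbon closes onto C3. This intermolecular (4+2) closure gives the 2-oxabicyclo[2.2.2]octadienone 18, and ring B appears when 18 expels CO2 in a thermal retro-(4+2) step driven by aromatisation. No stereocentre is created in 19, since the two bridgeheads of racemic 18 become the sp2 carbons C1 and C4. The step needs regioselectivity, and it needs the cycloaddition to outrun self-reaction of 11. The matched polarisation of the partners (ester on C3, oxygen on the alkyne) provides the first; the acetate provides the second by keeping the diene electron-poor and by masking the acidic enol that would protonate 11. The ring A oxygen sits on an sp carbon before the reaction and on an aromatic carbon after it, so no intermediate can eliminate it, and 11 has no hydrogen placed for a retro-ene loss of ketene on heating.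

Step 11
Reactants: 19 methyl 2-(acetyloxy)-6-{4-methoxy-2-(methoxymethoxy)-6-[(methoxymethoxy)methyl]phenoxy}-4-methylbenzoate
Product: 20 methyl 2-hydroxy-6-[2-hydroxy-6-(hydroxymethyl)-4-methoxyphenoxy]-4-methylbenzoate
Conditions: HCl (1.25 M in MeOH), 0 to 40 °C
Reagents that add atoms: none
Why: acid-catalysed methanolysis cleaves the aryl acetate (transesterification) and both MOM acetals (transacetalisation) in one operation; the methyl ester only exchanges with the solvent and the diaryl ether is inert.

Step 12
Reactants: 20 methyl 2-hydroxy-6-[2-hydroxy-6-(hydroxymethyl)-4-methoxyphenoxy]-4-methylbenzoate; 21 hexadecanoic acid (palmitic acid)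
Product: 22 betaethrin E, methyl 2-{2-[(hexadecanoyloxy)methyl]-6-hydroxy-4-methoxyphenoxy}-6-hydroxy-4-methylbenzoate
Conditions: PPh3, DIAD, 21 (1.2 equiv), THF, 0 °C to rt (DIAD added last)
Reagents that add atoms: none
Why: Mitsunobu esterification; only the primary benzylic alcohol can be turned into an alkoxyphosphonium ion that a carboxylate displaces at carbon, whereas a phenol oxygen on sp2 carbon cannot be displaced. The carboxylic acid is about five pKa units more acidic than the phenols, so it protonates the betaine and supplies the nucleophile, which keeps phenoxide alkylation down.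

## Compound list

1 | 2-hydroxy-4-methoxybenzaldehyde | COc1ccc(C=O)c(O)c1 | starting material
2 | 4-methoxy-2-(methoxymethoxy)benzaldehyde | COCOc1cc(OC)ccc1C=O | intermediate
3 | 4-methoxy-2-(methoxymethoxy)phenyl formate | COCOc1cc(OC)ccc1OC=O | intermediate
4 | 4-methoxy-2-(methoxymethoxy)phenol | COCOc1cc(OC)ccc1O | intermediate
5 | 2-hydroxy-5-methoxy-3-(methoxymethoxy)benzaldehyde | COCOc1cc(OC)cc(C=O)c1O | intermediate
6 | 2-{[(E)-1,2-dichloroethenyl]oxy}-5-methoxy-3-(methoxymethoxy)benzaldehyde | COCOc1cc(OC)cc(C=O)c1O/C(Cl)=C\Cl | intermediate
7 | (2-{[(E)-1,2-dichloroethenyl]oxy}-5-methoxy-3-(methoxymethoxy)phenyl)methanol | COCOc1cc(OC)cc(CO)c1O/C(Cl)=C\Cl | intermediate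
8 | 2-{[(E)-1,2-dichloroethenyl]oxy}-5-methoxy-1-(methoxymethoxy)-3-[(methoxymethoxy)methyl]benzene | COCOCc1cc(OC)cc(OCOC)c1O/C(Cl)=C\Cl | intermediate
9 | 2-[(chloroethynyl)oxy]-5-methoxy-1-(methoxymethoxy)-3-[(methoxymethoxy)methyl]benzene | ClC#COc1c(COCOC)cc(OC)cc1OCOC | intermediate
10 | lithium 2-{4-methoxy-2-(methoxymethoxy)-6-[(methoxymethoxy)methyl]phenoxy}ethynide | [Li]C#COc1c(COCOC)cc(OC)cc1OCOC | intermediate
11 | 2-(ethynyloxy)-5-methoxy-1-(methoxymethoxy)-3-[(methoxymethoxy)methyl]benzene | C#COc1c(COCOC)cc(OC)cc1OCOC | intermediate
12 | dimethyl malonate | COC(=O)CC(=O)OC | starting material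
13 | 2,2,6-trimethyl-4H-1,3-dioxin-4-one | CC1=CC(=O)OC(C)(C)O1 | starting material
14 | acetylketene (but-1-ene-1,3-dione) | CC(=O)C=C=O | intermediate
15 | dimethyl 2-(3-oxobutanoyl)propanedioate | COC(=O)C(C(=O)OC)C(=O)CC(C)=O | intermediate
16 | methyl 4-hydroxy-6-methyl-2-oxo-2H-pyran-3-carboxylate | COC(=O)c1c(O)cc(C)oc1=O | intermediate
17 | methyl 4-(acetyloxy)-6-methyl-2-oxo-2H-pyran-3-carboxylate | COC(=O)c1c(OC(C)=O)cc(C)oc1=O | intermediate
18 | methyl 8-(acetyloxy)-5-{4-methoxy-2-(methoxymethoxy)-6-[(methoxymethoxy)methyl]phenoxy}-1-methyl-3-oxo-2-oxabicyclo[2.2.2]octa-5,7-diene-4-carboxylate (racemic) | COC(=O)C12C(=O)OC(C)(C=C1OC(C)=O)C=C2Oc1c(COCOC)cc(OC)cc1OCOC | intermediate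
19 | methyl 2-(acetyloxy)-6-{4-methoxy-2-(methoxymethoxy)-6-[(methoxymethoxy)methyl]phenoxy}-4-methylbenzoate | COC(=O)c1c(OC(C)=O)cc(C)cc1Oc1c(COCOC)cc(OC)cc1OCOC | intermediate
20 | methyl 2-hydroxy-6-[2-hydroxy-6-(hydroxymethyl)-4-methoxyphenoxy]-4-methylbenzoate | COC(=O)c1c(O)cc(C)cc1Oc1c(CO)cc(OC)cc1O | intermediate
21 | hexadecanoic acid (palmitic acid) | CCCCCCCCCCCCCCCC(=O)O | starting material
22 | betaethrin E, methyl 2-{2-[(hexadecanoyloxy)methyl]-6-hydroxy-4-methoxyphenoxy}-6-hydroxy-4-methylbenzoate | CCCCCCCCCCCCCCCC(=O)OCc1cc(OC)cc(O)c1Oc1cc(C)cc(O)c1C(=O)OC | target

## Step count and least certain steps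

Total: 12 steps. Longest linear sequence: 10 steps (steps 1–7, 10, 11, 12); steps 8 and 9 form the convergent branch.

**Step 10 (key step).** The most likely failure is that thermal oligomerisation of the terminal ynol ether 11 outruns the cycloaddition. The 4-acetoxy and 6-methyl groups of 17 both slow the cycloaddition. Acyl transfer from 17 to traces of water would also free acidic 16, which would protonate 11.

Fallback: reverse the electronic sense of the cycloaddition. It sets out from 8 and comes back at 20. Acetylide 10, generated from 8 as in step 7, is trapped with methyl chloroformate to give methyl 3-{4-methoxy-2-(methoxymethoxy)-6-[(methoxymethoxy)methyl]phenoxy}prop-2-ynoate F1, a stable conjugated alkyne. The diene [(1-methoxy-3-methylbuta-1,3-dien-1-yl)oxy]trimethylsilane F2 is made from methyl 3-methylbut-2-enoate with LDA and Me3SiCl. Heating F1 with F2 in toluene should give, by normal-demand Diels–Alder reaction and loss of methanol, methyl 2-{4-methoxy-2-(methoxymethoxy)-6-[(methoxymethoxy)methyl]phenoxy}-4-methyl-6-[(trimethylsilyl)oxy]benzoate F3. Crude F3 is taken into the methanolic HCl of step 11 and arrives at 20.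

**Step 7.** The most likely failure is loss of the product during quench and isolation, by acid-catalysed hydration of the ynol ether or by polymerisation on concentration. If the mixture warms before the quench, lithiation next to a MOM group may also occur.

Fallback: from 8, acetylide 10 is quenched with Me3SiCl to give the silyl-capped alkyne trimethyl({4-methoxy-2-(methoxymethoxy)-6-[(methoxymethoxy)methyl]phenoxy}ethynyl)silane F4, which can be purified and stored. Treatment with Bu4NF in THF at −20 °C just before step 10 returns to 11.

**Step 4.** The most likely failure is sluggish O-vinylation, because the phenoxide of 5 is delocalised into the ortho aldehyde and shielded on both sides. Base-induced decay of dichloroacetylene would then consume the reagent.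

Fallback: change the order so that a more nucleophilic phenoxide is vinylated. From 5, NaBH4 in MeOH gives 2-(hydroxymethyl)-4-methoxy-6-(methoxymethoxy)phenol F5. K2CO3 with trichloroethylene in DMF deprotonates only the phenol of F5, and its O-vinylation rejoins the route at 7.

**Step 11.** The most likely failure is solvolytic ionisation of the benzylic C–O bond, assisted by the ortho aryloxy group, with capture by methanol. The alternative failure is incomplete cleavage of the benzylic MOM ether under conditions mild enough to avoid that ionisation.

Fallback: a two-stage, non-solvolytic deprotection from 19. ZnBr2 and n-PrSH in CH2Cl2 at 0 °C transfer both methoxymethyl groups to sulfur and give methyl 2-(acetyloxy)-6-[2-hydroxy-6-(hydroxymethyl)-4-methoxyphenoxy]-4-methylbenzoate F6. Catalytic K2CO3 in MeOH at 0 °C then removes the aryl acetate and returns to 20.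

**Step 12.** The most likely failure is competing alkylation of a phenol oxygen by the activated benzylic alcohol, which would give benzyl aryl ether oligomers. The ring A phenol is the likely culprit if the carboxylate concentration is low.

Fallback: enzymatic acylation from 20. Vinyl palmitate with immobilised lipase B of Candida antarctica in t-BuOMe at 40 °C acylates primary alcohols and leaves phenols untouched, and leads directly to 22. No new compound is made.

## Further compounds

F1 | step 10 | methyl 3-{4-methoxy-2-(methoxymethoxy)-6-[(methoxymethoxy)methyl]phenoxy}prop-2-ynoate | COC(=O)C#COc1c(COCOC)cc(OC)cc1OCOC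
F2 | step 10 | [(1-methoxy-3-methylbuta-1,3-dien-1-yl)oxy]trimethylsilane (E/Z mixture) | C=C(C)C=C(OC)O[Si](C)(C)C
F3 | step 10 | methyl 2-{4-methoxy-2-(methoxymethoxy)-6-[(methoxymethoxy)methyl]phenoxy}-4-methyl-6-[(trimethylsilyl)oxy]benzoate | COC(=O)c1c(O[Si](C)(C)C)cc(C)cc1Oc1c(COCOC)cc(OC)cc1OCOC
F4 | step 7 | trimethyl({4-methoxy-2-(methoxymethoxy)-6-[(methoxymethoxy)methyl]phenoxy}ethynyl)silane | C[Si](C)(C)C#COc1c(COCOC)cc(OC)cc1OCOC
F5 | step 4 | 2-(hydroxymethyl)-4-methoxy-6-(methoxymethoxy)phenol | COCOc1cc(OC)cc(CO)c1O
F6 | step 11 | methyl 2-(acetyloxy)-6-[2-hydroxy-6-(hydroxymethyl)-4-methoxyphenoxy]-4-methylbenzoate | COC(=O)c1c(OC(C)=O)cc(C)cc1Oc1c(CO)cc(OC)cc1O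
F0 | step 12 | none | none
A1 | alternative 1 | methyl 2-{[(1E)-2-({[tert-butyl(dimethyl)silyl]oxy}methyl)-4-diazo-3-oxobut-1-en-1-yl]oxy}-6-(methoxymethoxy)-4-methylbenzoate | COC(=O)c1c(OCOC)cc(C)cc1O/C=C(\CO[Si](C)(C)C(C)(C)C)C(=O)C=[N+]=[N-]
A2 | alternative 1 | methoxyacetylene | COC#C
A3 | alternative 1 | methyl 2-[2-({[tert-butyl(dimethyl)silyl]oxy}methyl)-6-hydroxy-4-methoxyphenoxy]-6-(methoxymethoxy)-4-methylbenzoate | COC(=O)c1c(OCOC)cc(C)cc1Oc1c(O)cc(OC)cc1CO[Si](C)(C)C(C)(C)C
A4 | alternative 2 | chelidonic acid (4-oxo-4H-pyran-2,6-dicarboxylic acid) | O=C(O)c1cc(=O)cc(C(=O)O)o1
A5 | alternative 2 | methyl 2-hydroxy-4-methyl-6-({4-oxo-6-[(trityloxy)methyl]-4H-pyran-2-yl}methoxy)benzoate | COC(=O)c1c(O)cc(C)cc1OCc1cc(=O)cc(COC(c2ccccc2)(c2ccccc2)c2ccccc2)o1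
A6 | alternative 2 | methyl 2-hydroxy-4-methyl-6-{[2,4,6-trioxo-7-(trityloxy)heptyl]oxy}benzoate | COC(=O)c1c(O)cc(C)cc1OCC(=O)CC(=O)CC(=O)COC(c1ccccc1)(c1ccccc1)c1ccccc1
A7 | alternative 2 | methyl 2-{2,4-dihydroxy-6-[(trityloxy)methyl]phenoxy}-6-hydroxy-4-methylbenzoate | COC(=O)c1c(O)cc(C)cc1Oc1c(O)cc(O)cc1COC(c1ccccc1)(c1ccccc1)c1ccccc1
A8 | alternative 3 | methyl 3-{4-methoxy-2-(methoxymethoxy)-6-[(methoxymethoxy)methyl]phenoxy}prop-2-ynoate | COC(=O)C#COc1c(COCOC)cc(OC)cc1OCOC
A9 | alternative 3 | [(1-methoxy-3-methylbuta-1,3-dien-1-yl)oxy]trimethylsilane (E/Z mixture) | C=C(C)C=C(OC)O[Si](C)(C)C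
A10 | alternative 3 | methyl 2-hydroxy-6-{4-methoxy-2-(methoxymethoxy)-6-[(methoxymethoxy)methyl]phenoxy}-4-methylbenzoate | COC(=O)c1c(O)cc(C)cc1Oc1c(COCOC)cc(OC)cc1OCOC
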